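The route rests on opening ring B at the C8–C9 bond (labdane numbering). A secondary radical at C9, on the arm of C10 that already carries the whole side chain, adds 6-exo-dig to a C8≡C17 alkyne held on the C5 arm. In one operation this closes ring B, creates the C8=C17 exocyclic methylene and the C9 stereocentre, and removes the C3 oxygen left over from ring A assembly. The precursor is a monocyclic ring A bis(thionocarbonate) whose C4, C5 and C10 stereocentres come from a catalytic enantioselective Diels–Alder reaction and a β-keto ester methylation. The feature exploited is the C9(H)–C8(=C17H2) unit next to quaternary C10, with trans-diequatorial arms on ring A.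

Key step: step 10

Remark: methyl 3-oxopent-4-enoate is taken as a catalogue compound, and the (R)-oxazaborolidinium catalyst of step 3 is assigned by the usual model for 2-substituted enals; its antipode is used should the sense prove opposite.

Step 1
Reactants: 1 pent-4-yn-1-ol
Product: 3 (2E)-2-methylhept-2-en-6-ynal, via pent-4-ynal 2 (not isolated)
Conditions: TEMPO (cat.), PhI(OAc)2, CH2Cl2, rt; then Ph3P=C(CH3)CHO, PhMe, 80 °C
Reagents that add atoms: 2-(triphenyl-λ5-phosphanylidene)propanal, CC(C=O)=P(c1ccccc1)(c1ccccc1)c1ccccc1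
Why: The oxoammonium oxidation stops at the volatile aldehyde, which is trapped in the same flask by a Wittig reaction with the stabilised formyl ylide; this should give the (E)-trisubstituted enal.

Step 2
Reactants: 4 methyl 3-oxopent-4-enoate
Product: 5 methyl (2Z)-3-{[tri(propan-2-yl)silyl]oxy}penta-2,4-dienoate
Conditions: i-Pr3SiOSO2CF3, Et3N, CH2Cl2, 0 °C
Reagents that add atoms: triisopropylsilyl trifluoromethanesulfonate, CC(C)[Si](C(C)C)(C(C)C)OS(=O)(=O)C(F)(F)F
Why: Soft enolisation of the β-keto ester (silyl enol ether formation) should give the (Z)-silyl enol ether, a 2-silyloxy diene whose ester-bearing terminus is the nucleophilic one.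

Step 3
Reactants: 3 (2E)-2-methylhept-2-en-6-ynal; 5 methyl (2Z)-3-{[tri(propan-2-yl)silyl]oxy}penta-2,4-dienoate
Product: 7 methyl (2S,3S)-2-(but-3-yn-1-yl)-3-formyl-3-methyl-6-oxocyclohexane-1-carboxylate (C1 epimers and enol), via silyl enol ether adduct 6 (not isolated)
Conditions: (R)-1-(2-methylphenyl)-3,3-diphenyltetrahydro-1H,3H-pyrrolo[1,2-c][1,3,2]oxazaborole·HN(SO2CF3)2 (20 mol %), CH2Cl2, −78 to −40 °C; then 1 M HCl, THF, 0 °C
Reagents that add atoms: none
Why: In this Lewis acid-catalysed Diels–Alder reaction the diene supplies C1–C4 and C19 and the enal C5–C10, C17 and C20; the silyloxy-activated terminus C4 bonds to the enal β-carbon C5 and the CH2 terminus C1 to C10, suprafacial addition to the (E)-enal places the formyl group trans and the C-methyl cis to the butynyl chain, and the chiral boron cation bound to the formyl group shields one enal face so that C5 and C10 are set absolutely, while the ester-bearing carbon is left uncontrolled and the enol ether is hydrolysed on work-up.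

Step 4
Reactants: 7 methyl (2S,3S)-2-(but-3-yn-1-yl)-3-formyl-3-methyl-6-oxocyclohexane-1-carboxylate
Product: 8 methyl (1R,2R,3S)-2-(but-3-yn-1-yl)-3-formyl-1,3-dimethyl-6-oxocyclohexane-1-carboxylate
Conditions: K2CO3, MeI, acetone, rt
Reagents that add atoms: iodomethane, CI
Why: In this C-alkylation of the β-keto ester enolate, methyl iodide should attack the face opposite the adjacent butynyl chain and the syn-axial C-methyl two carbons away, which sets the quaternary carbon with the ester cis to the chain.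

Step 5
Reactants: 9 (S)-citronellol, (3S)-3,7-dimethyloct-6-en-1-ol
Product: 10 tert-butyl{[(3S)-3,7-dimethyloct-6-en-1-yl]oxy}diphenylsilane
Conditions: t-BuPh2SiCl, imidazole, DMF, rt
Reagents that add atoms: tert-butyl(chloro)diphenylsilane, CC(C)(C)[Si](Cl)(c1ccccc1)c1ccccc1
Why: Imidazole-promoted silyl ether formation protects the primary alcohol and leaves the stereocentre untouched.

Step 6
Reactants: 10 tert-butyl{[(3S)-3,7-dimethyloct-6-en-1-yl]oxy}diphenylsilane
Product: 11 (4S)-6-[(tert-butyldiphenylsilyl)oxy]-4-methylhexanoic acid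
Conditions: NaIO4, KMnO4 (cat.), t-BuOH, aqueous pH 7 buffer, rt
Reagents that add atoms: sodium periodate, [Na+].[O-]I(=O)(=O)=O; potassium permanganate, [K+].[O-][Mn](=O)(=O)=O
Why: In this Lemieux–von Rudloff oxidation, catalytic permanganate dihydroxylates the trisubstituted alkene and periodate cleaves the diol and reoxidises manganese, which should give the acid and acetone without touching the silyl ether or the stereocentre.

Step 7
Reactants: 11 (4S)-6-[(tert-butyldiphenylsilyl)oxy]-4-methylhexanoic acid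
Product: 12 tert-butyl{[(3R)-5-iodo-3-methylpentyl]oxy}diphenylsilane
Conditions: PhI(OAc)2, I2, cyclohexane, hν (tungsten lamp), reflux
Reagents that add atoms: iodine, II
Why: In this Hunsdiecker-type iododecarboxylation the acyl hypoiodite fragments under light to a primary radical that iodine traps; the remote stereocentre is unaffected and its descriptor changes only through the priority rules.

Step 8
Reactants: 12 tert-butyl{[(3R)-5-iodo-3-methylpentyl]oxy}diphenylsilane; 8 methyl (1R,2R,3S)-2-(but-3-yn-1-yl)-3-formyl-1,3-dimethyl-6-oxocyclohexane-1-carboxylate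
Product: 15 methyl (1R,2R,3S)-2-(but-3-yn-1-yl)-3-[(4S)-6-[(tert-butyldiphenylsilyl)oxy]-1-hydroxy-4-methylhexyl]-6-hydroxy-1,3-dimethylcyclohexane-1-carboxylate (mixture of carbinol epimers), via Grignard reagent 13 (not isolated), via hydroxy ketone 14 (not isolated)
Conditions: 12, Mg, Et2O, rt; add to 8, THF, −78 °C; then MeOH, NaBH4, −78 to 0 °C
Reagents that add atoms: none
Why: Grignard addition at −78 °C should be selective for the aldehyde over the neopentyl ketone, the hindered ester and the alkyne C–H, and NaBH4 then reduces the ketone in the same flask; both new carbinol centres form as mixtures, which is harmless because both become radicals in step 10.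

Step 9
Reactants: 15 methyl (1R,2R,3S)-2-(but-3-yn-1-yl)-3-[(4S)-6-[(tert-butyldiphenylsilyl)oxy]-1-hydroxy-4-methylhexyl]-6-hydroxy-1,3-dimethylcyclohexane-1-carboxylate
Product: 16 methyl (1R,2R,3S)-2-(but-3-yn-1-yl)-3-[(4S)-6-[(tert-butyldiphenylsilyl)oxy]-4-methyl-1-[(phenoxycarbonothioyl)oxy]hexyl]-1,3-dimethyl-6-[(phenoxycarbonothioyl)oxy]cyclohexane-1-carboxylate (mixture of epimers)
Conditions: PhOC(S)Cl, pyridine, DMAP (cat.), MeCN, 40 °C
Reagents that add atoms: O-phenyl carbonochloridothioate, S=C(Cl)Oc1ccccc1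
Why: DMAP-catalysed acylation of both hindered secondary alcohols gives the thionocarbonates needed for Barton–McCombie chemistry under conditions that leave ester, alkyne and silyl ether alone.

Step 10
Reactants: 16 methyl (1R,2R,3S)-2-(but-3-yn-1-yl)-3-[(4S)-6-[(tert-butyldiphenylsilyl)oxy]-4-methyl-1-[(phenoxycarbonothioyl)oxy]hexyl]-1,3-dimethyl-6-[(phenoxycarbonothioyl)oxy]cyclohexane-1-carboxylate
Product: 17 methyl (1S,4aR,5S,8aR)-5-[(3S)-5-[(tert-butyldiphenylsilyl)oxy]-3-methylpentyl]-1,4a-dimethyl-6-methylidenedecahydronaphthalene-1-carboxylate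
Conditions: (Me3Si)3SiH (3 equiv) and AIBN (0.3 equiv) added over 6 h by syringe pump, PhMe (0.005 M), 90 °C
Reagents that add atoms: none
Why: A silyl radical adds to each C=S group and β-scission releases the C3 and C9 secondary radicals; the C3 radical simply takes hydrogen from the silane, while the C9 radical attacks C8 of the C8≡C17 alkyne and the resulting C17 vinyl radical is reduced to the exocyclic methylene. The closest known reaction type is a Barton–McCombie deoxygenation run as a radical cyclisation onto an alkyne. Ring B is closed in the 6-exo-dig mode. C9 is set in a chair-like transition state templated by ring A, whose C5 and C10 arms are trans-diequatorial: the side chain on the radical carbon should take the pseudo-equatorial position, away from the axial hydrogens at C5 and C7, which gives 9S with the C9 hydrogen anti to the C10 methyl. The step needs ring closure to outrun hydrogen transfer to C9 and needs silyl radicals to choose C=S over the alkyne; slow addition of the weak donor (Me3Si)3SiH at high dilution and the thiophilicity of silyl radicals should secure this, and exo closure onto the internal alkyne carbon is geometrically favoured over 7-endo attack. All carbinol epimers of 16 converge on the same product.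

Step 11
Reactants: 17 methyl (1S,4aR,5S,8aR)-5-[(3S)-5-[(tert-butyldiphenylsilyl)oxy]-3-methylpentyl]-1,4a-dimethyl-6-methylidenedecahydronaphthalene-1-carboxylate
Product: 18 (1S,4aR,5S,8aR)-5-[(3S)-5-[(tert-butyldiphenylsilyl)oxy]-3-methylpentyl]-1,4a-dimethyl-6-methylidenedecahydronaphthalene-1-carboxylic acid
Conditions: n-PrSLi, HMPA, rt; then 1 M HCl
Reagents that add atoms: none
Why: In this SN2 dealkylation the thiolate attacks the methyl carbon of the ester, so cleavage does not depend on access to the hindered axial carbonyl and should leave alkene and silyl ether untouched.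

Step 12
Reactants: 18 (1S,4aR,5S,8aR)-5-[(3S)-5-[(tert-butyldiphenylsilyl)oxy]-3-methylpentyl]-1,4a-dimethyl-6-methylidenedecahydronaphthalene-1-carboxylic acid
Product: 19 imbricatolic acid, (1S,4aR,5S,8aR)-5-[(3S)-5-hydroxy-3-methylpentyl]-1,4a-dimethyl-6-methylidenedecahydronaphthalene-1-carboxylic acid
Conditions: Bu4NF, THF, rt; NH4Cl (aq)
Reagents that add atoms: none
Why: Fluoride-induced cleavage of the Si–O bond (desilylation) should liberate the primary alcohol without affecting the alkene or the acid.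

Step 13
Reactants: 19 imbricatolic acid
Product: 20 (1S,4aR,5S,8aR)-1,4a-dimethyl-6-methylidene-5-[(3S)-3-methyl-5-(octadecanoyloxy)pentyl]decahydronaphthalene-1-carboxylic acid (CNP0298278.1)
Conditions: immobilised Candida antarctica lipase B, vinyl stearate, PhMe, 40 °C
Reagents that add atoms: vinyl octadecanoate, CCCCCCCCCCCCCCCCCC(=O)OC=C
Why: Transesterification catalysed by a lipase (serine hydrolase class) should acylate the primary alcohol irreversibly, since vinyl alcohol tautomerises to acetaldehyde, while the hindered tertiary carboxylic acid is not accepted by the enzyme.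

Compound list
1 | pent-4-yn-1-ol | C#CCCCO | starting material
2 | pent-4-ynal | C#CCCC=O | intermediate
3 | (2E)-2-methylhept-2-en-6-ynal | C#CCC/C=C(\C)C=O | intermediate
4 | methyl 3-oxopent-4-enoate | C=CC(=O)CC(=O)OC | starting material
5 | methyl (2Z)-3-{[tri(propan-2-yl)silyl]oxy}penta-2,4-dienoate | C=C/C(O[Si](C(C)C)(C(C)C)C(C)C)=C/C(=O)OC | intermediate
6 | methyl (5S,6S)-6-(but-3-yn-1-yl)-5-formyl-5-methyl-2-{[tri(propan-2-yl)silyl]oxy}cyclohex-2-ene-1-carboxylate (C1 epimers; formyl trans to the butynyl chain) | C#CCC[C@@H]1[C@](C)(CC=C(O[Si](C(C)C)(C(C)C)C(C)C)C1C(=O)OC)C=O | intermediate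
7 | methyl (2S,3S)-2-(but-3-yn-1-yl)-3-formyl-3-methyl-6-oxocyclohexane-1-carboxylate (C1 epimers and enol) | C#CCC[C@@H]1[C@](C)(CCC(=O)C1C(=O)OC)C=O | intermediate
8 | methyl (1R,2R,3S)-2-(but-3-yn-1-yl)-3-formyl-1,3-dimethyl-6-oxocyclohexane-1-carboxylate (ester cis, formyl trans to the butynyl chain) | C#CCC[C@@H]1[C@](C)(CCC(=O)[C@]1(C)C(=O)OC)C=O | intermediate
9 | (S)-citronellol, (3S)-3,7-dimethyloct-6-en-1-ol | CC(C)=CCC[C@H](C)CCO | starting material
10 | tert-butyl{[(3S)-3,7-dimethyloct-6-en-1-yl]oxy}diphenylsilane | CC(C)=CCC[C@H](C)CCO[Si](c1ccccc1)(c1ccccc1)C(C)(C)C | intermediate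
11 | (4S)-6-[(tert-butyldiphenylsilyl)oxy]-4-methylhexanoic acid | OC(=O)CC[C@H](C)CCO[Si](c1ccccc1)(c1ccccc1)C(C)(C)C | intermediate
12 | tert-butyl{[(3R)-5-iodo-3-methylpentyl]oxy}diphenylsilane | ICC[C@H](C)CCO[Si](c1ccccc1)(c1ccccc1)C(C)(C)C | intermediate
13 | {(3R)-5-[(tert-butyldiphenylsilyl)oxy]-3-methylpentyl}magnesium iodide | I[Mg]CC[C@H](C)CCO[Si](c1ccccc1)(c1ccccc1)C(C)(C)C | intermediate
14 | methyl (1R,2R,3S)-2-(but-3-yn-1-yl)-3-[(4S)-6-[(tert-butyldiphenylsilyl)oxy]-1-hydroxy-4-methylhexyl]-1,3-dimethyl-6-oxocyclohexane-1-carboxylate (carbinol epimers) | C#CCC[C@@H]1[C@](C)(CCC(=O)[C@]1(C)C(=O)OC)C(O)CC[C@H](C)CCO[Si](c2ccccc2)(c2ccccc2)C(C)(C)C | intermediate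
15 | methyl (1R,2R,3S)-2-(but-3-yn-1-yl)-3-[(4S)-6-[(tert-butyldiphenylsilyl)oxy]-1-hydroxy-4-methylhexyl]-6-hydroxy-1,3-dimethylcyclohexane-1-carboxylate (carbinol epimers) | C#CCC[C@@H]1[C@](C)(CCC(O)[C@]1(C)C(=O)OC)C(O)CC[C@H](C)CCO[Si](c2ccccc2)(c2ccccc2)C(C)(C)C | intermediate
16 | methyl (1R,2R,3S)-2-(but-3-yn-1-yl)-3-[(4S)-6-[(tert-butyldiphenylsilyl)oxy]-4-methyl-1-[(phenoxycarbonothioyl)oxy]hexyl]-1,3-dimethyl-6-[(phenoxycarbonothioyl)oxy]cyclohexane-1-carboxylate (epimers at the two oxygenated carbons) | C#CCC[C@@H]1[C@](C)(CCC(OC(=S)Oc2ccccc2)[C@]1(C)C(=O)OC)C(OC(=S)Oc2ccccc2)CC[C@H](C)CCO[Si](c2ccccc2)(c2ccccc2)C(C)(C)C | intermediate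
17 | methyl (1S,4aR,5S,8aR)-5-[(3S)-5-[(tert-butyldiphenylsilyl)oxy]-3-methylpentyl]-1,4a-dimethyl-6-methylidenedecahydronaphthalene-1-carboxylate | C=C1CC[C@@H]2[C@](C)(CCC[C@]2(C)C(=O)OC)[C@H]1CC[C@H](C)CCO[Si](c3ccccc3)(c3ccccc3)C(C)(C)C | intermediate
18 | (1S,4aR,5S,8aR)-5-[(3S)-5-[(tert-butyldiphenylsilyl)oxy]-3-methylpentyl]-1,4a-dimethyl-6-methylidenedecahydronaphthalene-1-carboxylic acid | C=C1CC[C@@H]2[C@](C)(CCC[C@]2(C)C(=O)O)[C@H]1CC[C@H](C)CCO[Si](c3ccccc3)(c3ccccc3)C(C)(C)C | intermediate
19 | imbricatolic acid, (1S,4aR,5S,8aR)-5-[(3S)-5-hydroxy-3-methylpentyl]-1,4a-dimethyl-6-methylidenedecahydronaphthalene-1-carboxylic acid | C=C1CC[C@@H]2[C@](C)(CCC[C@]2(C)C(=O)O)[C@H]1CC[C@H](C)CCO | intermediate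
20 | (1S,4aR,5S,8aR)-1,4a-dimethyl-6-methylidene-5-[(3S)-3-methyl-5-(octadecanoyloxy)pentyl]decahydronaphthalene-1-carboxylic acid | C=C1CC[C@@H]2[C@](C)(CCC[C@]2(C)C(=O)O)[C@H]1CC[C@H](C)CCOC(=O)CCCCCCCCCCCCCCCCC | target

Total step count: 13. Longest linear sequence: 9 steps (steps 1, 3, 4, 8, 9, 10, 11, 12, 13; the branch through steps 5, 6, 7 is equally long).

Steps most likely to fail

Step 10 (radical ring closure). What may go wrong is hydrogen transfer to the C9 radical, or a 1,5-hydrogen shift from the propargylic C7–H, before the ring closes, and insufficient face discrimination at C9. The fallback reverses the roles of C8 and C9 and sets out from 8 and 12. Iodide 12 and PPh3 (MeCN, 80 °C) give {(3R)-5-[(tert-butyldiphenylsilyl)oxy]-3-methylpentyl}triphenylphosphonium iodide F1. Its ylide (NaN(SiMe3)2, THF, −78 °C) should react only with the aldehyde of 8 and give the (Z)-1,7-enyne ketone F2. A palladium hydride-mediated reductive cyclisation (Pd2(dba)3·CHCl3, P(o-tolyl)3, AcOH, Et3SiH, PhH, rt) then adds H–Pd to the alkyne with palladium at C8, inserts the C9=C11 alkene in the 6-exo mode and reduces the C11–Pd bond, giving the decalone F3. NaBH4 gives the alcohol F4, PhOC(S)Cl with DMAP the thionocarbonate F5, and (Me3Si)3SiH with AIBN removes the C3 oxygen and returns to the route at 17.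

Step 3 (Diels–Alder reaction). What may go wrong is addition of the silyloxy diene to the activated formyl group (hetero-Diels–Alder or aldol-type) instead of the C=C bond, slow reaction of the trisubstituted enal, or erosion of enantioselectivity. The fallback gives up asymmetric catalysis at this point and sets out from 3 and 5. They are combined with the achiral Lewis acid Me2AlCl (CH2Cl2, −40 °C) or simply heated (PhMe, 110 °C). Hydrolysis and methylation as in steps 3 and 4 then give racemic material, that is 6, 7 and 8 together with the enantiomeric adduct F6, the enantiomeric β-keto ester F7 and the enantiomeric keto aldehyde F8. Preparative chromatography on a chiral stationary phase separates 8 from F8, and the route is rejoined at 8.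

Step 8 (side-chain addition). What may go wrong is β-hydride reduction or slow addition at the neopentyl aldehyde, and enolisation of or attack on the ketone. The fallback sets out from 12 and 8 and replaces the Grignard reagent by a Nozaki–Hiyama–Kishi-type alkylation (CrCl2, cobalt phthalocyanine CoC32H16N8 cat., DMF, rt), which adds alkyl iodides to aldehydes in the presence of ketones and esters. It gives 14, which NaBH4 reduces to 15, where the route is rejoined; no new compound arises.

Further compounds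
F1 | step 10 | {(3R)-5-[(tert-butyldiphenylsilyl)oxy]-3-methylpentyl}triphenylphosphonium iodide | c1ccccc1[P+](c1ccccc1)(c1ccccc1)CC[C@H](C)CCO[Si](c1ccccc1)(c1ccccc1)C(C)(C)C.[I-]
F2 | step 10 | methyl (1R,2R,3R)-2-(but-3-yn-1-yl)-3-[(1Z,4S)-6-[(tert-butyldiphenylsilyl)oxy]-4-methylhex-1-en-1-yl]-1,3-dimethyl-6-oxocyclohexane-1-carboxylate | C#CCC[C@@H]1[C@](C)(CCC(=O)[C@]1(C)C(=O)OC)/C=C\C[C@H](C)CCO[Si](c2ccccc2)(c2ccccc2)C(C)(C)C
F3 | step 10 | methyl (1R,4aR,5S,8aR)-5-[(3S)-5-[(tert-butyldiphenylsilyl)oxy]-3-methylpentyl]-1,4a-dimethyl-6-methylidene-2-oxodecahydronaphthalene-1-carboxylate | C=C1CC[C@@H]2[C@](C)(CCC(=O)[C@]2(C)C(=O)OC)[C@H]1CC[C@H](C)CCO[Si](c3ccccc3)(c3ccccc3)C(C)(C)C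
F4 | step 10 | methyl (1R,4aR,5S,8aR)-5-[(3S)-5-[(tert-butyldiphenylsilyl)oxy]-3-methylpentyl]-2-hydroxy-1,4a-dimethyl-6-methylidenedecahydronaphthalene-1-carboxylate (C2 epimers) | C=C1CC[C@@H]2[C@](C)(CCC(O)[C@]2(C)C(=O)OC)[C@H]1CC[C@H](C)CCO[Si](c3ccccc3)(c3ccccc3)C(C)(C)C
F5 | step 10 | methyl (1R,4aR,5S,8aR)-5-[(3S)-5-[(tert-butyldiphenylsilyl)oxy]-3-methylpentyl]-1,4a-dimethyl-6-methylidene-2-[(phenoxycarbonothioyl)oxy]decahydronaphthalene-1-carboxylate (C2 epimers) | C=C1CC[C@@H]2[C@](C)(CCC(OC(=S)Oc3ccccc3)[C@]2(C)C(=O)OC)[C@H]1CC[C@H](C)CCO[Si](c3ccccc3)(c3ccccc3)C(C)(C)C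
F6 | step 3 | methyl (5R,6R)-6-(but-3-yn-1-yl)-5-formyl-5-methyl-2-{[tri(propan-2-yl)silyl]oxy}cyclohex-2-ene-1-carboxylate | C#CCC[C@H]1[C@@](C)(CC=C(O[Si](C(C)C)(C(C)C)C(C)C)C1C(=O)OC)C=O
F7 | step 3 | methyl (2R,3R)-2-(but-3-yn-1-yl)-3-formyl-3-methyl-6-oxocyclohexane-1-carboxylate | C#CCC[C@H]1[C@@](C)(CCC(=O)C1C(=O)OC)C=O
F8 | step 3 | methyl (1S,2S,3R)-2-(but-3-yn-1-yl)-3-formyl-1,3-dimethyl-6-oxocyclohexane-1-carboxylate | C#CCC[C@H]1[C@@](C)(CCC(=O)[C@@]1(C)C(=O)OC)C=O
F0 | step 8 | none | none
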